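Late in a run I read the ratio [Q]/[L] as a measure of how long L has been exposed. The flasks, the readings and the questions:

in all of them: Z 0.63 mM (held); J 0.46 mM
- north: G 13 mM; E 6.5 mM; temperature 105 °C; run made earlier
- south-east: G 13 mM; E 3.2 mM; temperature 116 °C; run made earlier
- east: G 13 mM; E 4.9 mM; temperature 105 °C; run made earlier
- zeta: G 13 mM; E 6.50 mM; temperature 110 °C; everything together at the start; time 30 h
- theta: G 13 mM (fed, over 20 h); E 6.50 mM; the addition at 70 °C, then warmed to 110 °C; the feed brings no volume worth counting; time 30 h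
- epsilon: G 13 mM; E 6.50 mM; everything together at the start at 70 °C, warmed to 110 °C at 20 h; time 30 h
- eta: G 13 mM (in portions, 4, over 20 h); E 6.50 mM; temperature 110 °C; first portion at the start, last at 20 h; time 30 h
- gamma: G 13 mM (fed, over 20 h); E 6.50 mM; temperature 110 °C; all else is in the flask from the start; the feed brings no volume worth counting; time 30 h

- north (time / h: L / %, Q / %): 1.33: 3.3, 0.3; 2.50: 4.6, 0; 5.00: 8.3, 0; 10.0: 15.9, 0; 20.0: 28.0, 6.1
- south-east (time / h: L / %, Q / %): 2.50: 5.1, 0.2; 5.00: 9.7, 3.9; 8.00: 16.8, 3.9; 15.0: 25.8, 8.8; 30.0: 40.2, 19.9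
- east (time / h: L / %, Q / %): 2.50: 6.6, 0.5; 5.00: 10.3, 0.4; 8.00: 13.7, 0.9; 15.0: 22.7, 3.9; 30.0: 36.4, 9.3

(readings scatter by 1 percentage point)

- at the start none of Z is in solution

* which flask leads in share of L in L plus Q ("all alike" within 1.5 percentage points) (zeta / theta / epsilon / eta / gamma / all alike)
* share of L in L plus Q at the end, zeta
* share of L in L plus Q at the end, theta
* share of L in L plus Q at the end, epsilon
* share of L in L plus Q at the end, eta
* share of L in L plus Q at the end, gamma

I read the last row of each table. If L grows about steadily, its mean age is half the elapsed time, so twice the ratio over that time is a rate. North, last read at 20.0 h, gives 0.0218 h⁻¹. East, at the same 105 °C with less E and a longer run, gives 0.0170 h⁻¹. South-east, at 116 °C, gives 0.0330 h⁻¹, twice the east value.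

110 °C lies near the middle of 105 °C and 116 °C, and E differs between these runs too, but I assume it has no bearing on this ratio. So I take the geometric mean of the east and south-east readings, 0.0237 h⁻¹: this is the ageing clock, the rise of [Q]/[L] per hour of mean age of L at 110 °C. The share of L in L plus Q, the selectivity, is then one over one plus clock times age.

For zeta the age is half of 30 h, so my share is 73.8 %. Theta spends 10.0 h hot, and I count the hours at 70 °C as nothing. L made while hot ages for half of that stretch and L from the cold feed for the whole of it, so my share lies between 80.8 % and 89.4 %, higher than zeta's.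

The forecast names theta: zeta 75 %, theta 90.5 %, epsilon 89.5 %, eta 82 %, gamma 82.5 %. For theta and epsilon its ground is “and little Q forms”. Its theta stands above my upper end.

The flasks give theta as leader: zeta 70.0 %, theta 83.1 %, epsilon 81.6 %, eta 75.1 %, gamma 75.4 %.

    Z ⇌ X, rate k1*(csat - [X]) (kL = 8.50 h⁻¹)
    G + X + J → J + L (k = 90000 M⁻² h⁻¹, Ea = 42.0 kJ mol⁻¹)
    E + X + J → J + D (k = 1.00 × 10⁵ M⁻² h⁻¹, Ea = 57.0 kJ mol⁻¹)
    L ⇌ Q (K = 0.790, k = 0.0370 h⁻¹, Ea = 119 kJ mol⁻¹, ΔH = −44.0 kJ mol⁻¹)
    (constants at 110 °C)

Theta has not come to rest. At 30.0 h its [Q]/[L] is 0.203, which the clock reads as 8.57 h of mean age, less than the hot stretch, and 74.4 % of its G is still there. This is kinetic control. Zeta's ratio at 30.0 h, 0.428, reads as 18.1 h. Ten times the time, 300 h, takes theta's G down to 0.0697 % and its share from 83.1 % to 55.9 %, and zeta's share at that time is also 55.9 %.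

The readings stem from a simulated flask for an exercise; the scatter is artificial.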